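**Plan**

- Cuts: (a) the eight phenol O–MOM bonds, last. (b) In the styryl-bearing dihydrobenzofuran (unit A), three bonds at once: C3–C6' (to the aromatic carbon of the second benzofuran, unit B), C2–C3 and C2–O1. (c) The same three bonds in unit B (C3'–aryl, C2'–C3', C2'–O1'). (d) The aryl–vinyl bond of the stilbene.
- Enabling feature: in both units C3 is a diarylmethine on C3a, and C3a lies between C7a (which bears O1) and the oxygenated C4. O1–C7a–C3a–C3 is therefore the heterodiene of an ortho-quinone methide. A 2,6-dioxygenated benzaldehyde (formyl C = C3) releases it once an aryl metal has added. C2 (benzylic, O-bound) is a benzylidene 1,1-dipole, that is, a sulfonium benzylide.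
- Forward: one aldehyde (12) feeds both units. Unit B is assembled from aryllithium + O-Boc aldehyde + benzylide. Its C6' bromide becomes the next aryllithium, and the same cascade with the stilbene aldehyde builds unit A and joins the halves. Global deprotection follows.
- Stereochemistry: C2/C2' come from the shielded ylide face of C2-symmetric (2R,5R)-2,5-dimethylthiolane and SN2 closure. C3/C3' come from the anti approach that leads to the trans ring. The E-alkene comes from the Heck reaction.

Key step: step 16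

Assumption: the ylide of (2R,5R)-3 is taken to react through the same open face as in its benzylidene transfer to aldehydes, which gives (S,S)-epoxides. With O1 in place of the epoxide O and C3 in place of the aldehyde C, this corresponds to 2R. If the sense were opposite, the enantiomeric sulfide from (2R,5R)-hexane-2,5-diol would be used. MOM = methoxymethyl.

**Step 1**
Reactants: 1 (2S,5S)-hexane-2,5-diol
Product: 2 (2S,5S)-hexane-2,5-diyl dimethanesulfonate
Conditions: MsCl, Et3N, CH2Cl2, 0 °C
Reagents that add atoms: methanesulfonyl chloride CS(=O)(=O)Cl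
Why: Mesylate formation takes place at oxygen, so both stereocentres are retained.

**Step 2**
Reactants: 2 (2S,5S)-hexane-2,5-diyl dimethanesulfonate
Product: 3 (2R,5R)-2,5-dimethylthiolane
Conditions: Na2S·9H2O, EtOH, rt
Reagents that add atoms: sodium sulfide [Na+].[Na+].[S-2]
Why: Double SN2 displacement by sulfide (intermolecular, then 5-exo-tet) inverts both centres and gives the C2-symmetric (R,R)-thiolane.

**Step 3**
Reactants: 4 2,4-dihydroxybenzaldehyde
Product: 5 2,4-bis(methoxymethoxy)benzaldehyde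
Conditions: NaH, MOMCl, DMF, 0 °C to rt
Reagents that add atoms: chloromethyl methyl ether COCCl
Why: Williamson-type O-alkylation of both phenoxides, with NaH also freeing the hydrogen-bonded ortho phenol.

**Step 4**
Reactants: 5 2,4-bis(methoxymethoxy)benzaldehyde
Product: 6 [2,4-bis(methoxymethoxy)phenyl]methanol
Conditions: NaBH4, MeOH, 0 °C
Reagents that add atoms: none
Why: Borohydride reduction of the aldehyde, to which MOM acetals are inert.

**Step 5**
Reactants: 6 [2,4-bis(methoxymethoxy)phenyl]methanol; 3 (2R,5R)-2,5-dimethylthiolane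
Product: 9 (2R,5R)-1-[2,4-bis(methoxymethoxy)benzyl]-2,5-dimethylthiolanium tetrafluoroborate, via benzylic mesylate 7 (not isolated), via thiolanium mesylate 8 (not isolated)
Conditions: Ms2O, iPr2NEt, 3, CH2Cl2, -30 °C to rt; cold aq NaBF4 wash
Reagents that add atoms: sodium tetrafluoroborate [Na+].F[B-](F)(F)F
Why: S-alkylation of a dialkyl sulfide by a benzylic sulfonate made in situ under basic conditions that spare the MOM acetals, then anion metathesis; the two lone pairs of C2-symmetric 3 are equivalent, so a single salt forms.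

**Step 6**
Reactants: 10 4-bromo-2,6-dimethoxybenzaldehyde
Product: 11 4-bromo-2,6-dihydroxybenzaldehyde
Conditions: BBr3, CH2Cl2, -78 °C to rt; H2O
Reagents that add atoms: none
Why: Lewis-acid aryl methyl ether cleavage, assisted by chelation to the ortho formyl group.

**Step 7**
Reactants: 11 4-bromo-2,6-dihydroxybenzaldehyde
Product: 12 4-bromo-2-hydroxy-6-(methoxymethoxy)benzaldehyde
Conditions: MOMCl (1 equiv), iPr2NEt, CH2Cl2, 0 °C
Reagents that add atoms: chloromethyl methyl ether COCCl
Why: Selective mono-O-alkylation, because after the first capping the remaining phenol is locked in a hydrogen bond to the formyl oxygen and is much less nucleophilic.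

**Step 8**
Reactants: 12 4-bromo-2-hydroxy-6-(methoxymethoxy)benzaldehyde
Product: 13 5-bromo-2-formyl-3-(methoxymethoxy)phenyl tert-butyl carbonate
Conditions: Boc2O, iPr2NEt, DMAP (cat.), CH2Cl2, 0 °C to rt
Reagents that add atoms: di-tert-butyl dicarbonate CC(C)(C)OC(=O)OC(=O)OC(C)(C)C
Why: DMAP-catalysed O-acylation installs the group that later migrates and leaves in the quinone methide cascade.

**Step 9**
Reactants: 14 5-bromobenzene-1,3-diol
Product: 15 1-bromo-3,5-bis(methoxymethoxy)benzene
Conditions: MOMCl, iPr2NEt, CH2Cl2, 0 °C to rt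
Reagents that add atoms: chloromethyl methyl ether COCCl
Why: Standard MOM protection of two free phenols.

**Step 10**
Reactants: 15 1-bromo-3,5-bis(methoxymethoxy)benzene; 13 5-bromo-2-formyl-3-(methoxymethoxy)phenyl tert-butyl carbonate; 9 (2R,5R)-1-[2,4-bis(methoxymethoxy)benzyl]-2,5-dimethylthiolanium tetrafluoroborate
Product: 21 (2R,3R)-6-bromo-2-[2,4-bis(methoxymethoxy)phenyl]-3-[3,5-bis(methoxymethoxy)phenyl]-4-(methoxymethoxy)-2,3-dihydro-1-benzofuran, via aryllithium 16 (not isolated), via phenoxide carbonate 17 (not isolated), via thiolanium benzylide 18 (not isolated), via ortho-quinone methide 19 (not isolated), via betaine 20 (not isolated)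
Conditions: 15, t-BuLi (2.0 equiv), THF, -78 °C; add 13, -78 °C; add 18 (made apart from 9, LiHMDS, THF, -78 °C); MgBr2·OEt2, -78 to 0 °C; H2O
Reagents that add atoms: none
Why: Proposed new method: the cascade of step 16 is first run on simpler parts: 16 adds to the formyl group of 13 faster than it exchanges with the aryl bromide, Boc transfer gives 17, Mg(II) releases methide 19, benzylide 18 adds 1,4 to give betaine 20, and the phenoxide closes the ring 5-exo-tet with inversion at C2; the closest known reaction types are the organometal-triggered o-quinone methide generation from O-Boc salicylaldehydes and the trans-selective [4+1] annulation of sulfur ylides with o-quinone methides, the new element being a semistabilised benzylide on a chiral thiolane, whose shielded face should set 2R and whose anti (aryl/aryl, sulfonium/arene) approach should set 3R.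

**Step 11**
Reactants: 22 4-ethenylphenyl acetate (4-acetoxystyrene)
Product: 24 1-ethenyl-4-(methoxymethoxy)benzene, via sodium 4-ethenylphenoxide 23 (not isolated)
Conditions: NaOMe (1.05 equiv), THF, 0 °C; MOMCl, 0 °C to rt
Reagents that add atoms: chloromethyl methyl ether COCCl
Why: Methoxide transesterifies the aryl acetate and the phenoxide is O-alkylated in the same flask, which avoids handling polymerisable 4-vinylphenol.

**Step 12**
Reactants: 12 4-bromo-2-hydroxy-6-(methoxymethoxy)benzaldehyde; 24 1-ethenyl-4-(methoxymethoxy)benzene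
Product: 25 2-hydroxy-6-(methoxymethoxy)-4-{(E)-2-[4-(methoxymethoxy)phenyl]ethenyl}benzaldehyde
Conditions: Pd(OAc)2 (cat.), P(o-tol)3, Et3N, DMF, 90 °C
Reagents that add atoms: none
Why: Heck reaction of a bromide activated by the para formyl group; syn insertion at the terminal carbon and syn β-hydride elimination give the E-stilbene.

**Step 13**
Reactants: 25 2-hydroxy-6-(methoxymethoxy)-4-{(E)-2-[4-(methoxymethoxy)phenyl]ethenyl}benzaldehyde
Product: 26 tert-butyl 2-formyl-3-(methoxymethoxy)-5-{(E)-2-[4-(methoxymethoxy)phenyl]ethenyl}phenyl carbonate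
Conditions: Boc2O, iPr2NEt, DMAP (cat.), CH2Cl2, 0 °C to rt
Reagents that add atoms: di-tert-butyl dicarbonate CC(C)(C)OC(=O)OC(=O)OC(C)(C)C
Why: The same DMAP-catalysed O-acylation as in step 8, to which alkene, acetals and aldehyde are inert.

**Step 14**
Reactants: 27 4-(hydroxymethyl)phenol
Product: 28 [4-(methoxymethoxy)phenyl]methanol
Conditions: MOMCl (1 equiv), K2CO3, acetone, 0 °C to rt
Reagents that add atoms: chloromethyl methyl ether COCCl
Why: Carbonate deprotonates only the phenol, so Williamson-type alkylation is selective for the phenoxide over the benzylic alcohol.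

**Step 15**
Reactants: 28 [4-(methoxymethoxy)phenyl]methanol; 3 (2R,5R)-2,5-dimethylthiolane
Product: 31 (2R,5R)-1-[4-(methoxymethoxy)benzyl]-2,5-dimethylthiolanium tetrafluoroborate, via benzylic mesylate 29 (not isolated), via thiolanium mesylate 30 (not isolated)
Conditions: Ms2O, iPr2NEt, 3, CH2Cl2, -30 °C to rt; cold aq NaBF4 wash
Reagents that add atoms: sodium tetrafluoroborate [Na+].F[B-](F)(F)F
Why: The same S-alkylation of the sulfide by an in situ benzylic sulfonate and anion metathesis as in step 5.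

**Step 16**
Reactants: 21 (2R,3R)-6-bromo-2-[2,4-bis(methoxymethoxy)phenyl]-3-[3,5-bis(methoxymethoxy)phenyl]-4-(methoxymethoxy)-2,3-dihydro-1-benzofuran; 26 tert-butyl 2-formyl-3-(methoxymethoxy)-5-{(E)-2-[4-(methoxymethoxy)phenyl]ethenyl}phenyl carbonate; 31 (2R,5R)-1-[4-(methoxymethoxy)benzyl]-2,5-dimethylthiolanium tetrafluoroborate
Product: 37 octakis(methoxymethyl) ether of the target with (2R,3R,2'R,3'R) configuration, via aryllithium 32 (not isolated), via phenoxide carbonate 33 (not isolated), via thiolanium benzylide 34 (not isolated), via ortho-quinone methide 35 (not isolated), via betaine 36 (not isolated)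
Conditions: 21, t-BuLi (2.0 equiv), THF, -78 °C; add 26, -78 °C; add 34 (made apart from 31, LiHMDS, THF, -78 °C); MgBr2·OEt2, -78 to 0 °C; H2O
Reagents that add atoms: none
Why: Proposed new method: aryllithium 32 adds to the formyl carbon of 26 (this makes the C3–C6' bond), the alkoxide takes over the neighbouring Boc group to give phenoxide 33, Mg(II) triggers loss of tert-butyl carbonate to give ortho-quinone methide 35, and benzylide 34 attacks its exocyclic carbon with rearomatisation to betaine 36. Phenoxide O1 then displaces the thiolane at C2 in a 5-exo-tet SN2 closure with inversion, which forms the only new ring; should this closure drift towards SN1, C3 would still steer it to the same trans ring. The closest known reaction types are the organometal-triggered o-quinone methide cascade of O-Boc salicylaldehydes with a second nucleophile, the trans-selective [4+1] annulation of sulfur ylides with o-quinone methides, and benzylidene transfer from C2-symmetric thiolanium ylides; what is new is their merger with a semistabilised chiral benzylide. C2 is controlled by the sulfide: in the ylide conformer with the aryl group turned away from the thiolane ring, the methyl group cis to the ylide carbon shields one face, which gives the S-configured sulfonium carbon in 36 and, after inversion, 2R. C3 follows from the staggered open transition state in which the sulfonium group is anti to the bulky 2,6-dioxygenated ring and the two aryl groups are anti, which is the conformer that closes to the trans ring, so 3R results and the remote centres of unit B play no part. The step needs aldehyde-before-carbonate attack, no ylide epoxidation, and attack at the methide carbon rather than at the styryl terminus; these rest on the order of addition at -78 °C, on the release of 35 only after the aldehyde is consumed, and on the aromatisation that only attack at C3 gains.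

**Step 17**
Reactants: 37 octakis(methoxymethyl) ether of the target
Product: 38 (2R,3R)-3-[(2R,3R)-2-(2,4-dihydroxyphenyl)-3-(3,5-dihydroxyphenyl)-4-hydroxy-2,3-dihydro-1-benzofuran-6-yl]-2-(4-hydroxyphenyl)-6-[(E)-2-(4-hydroxyphenyl)ethenyl]-2,3-dihydro-1-benzofuran-4-ol (target)
Conditions: HCl (1.25 M in MeOH), THF, 40 °C, Ar, dark
Reagents that add atoms: none
Why: Acid-catalysed transacetalisation of the eight aryl MOM acetals to dimethoxymethane; reversible ionisation at C2 or C2' can only return the more stable trans rings because C3 and C3' are untouched, so no stereocentre is lost.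

**Compound list**

1 | (2S,5S)-hexane-2,5-diol | C[C@H](O)CC[C@H](C)O | starting material
2 | (2S,5S)-hexane-2,5-diyl dimethanesulfonate | C[C@H](OS(C)(=O)=O)CC[C@H](C)OS(C)(=O)=O | intermediate
3 | (2R,5R)-2,5-dimethylthiolane | C[C@@H]1CC[C@@H](C)S1 | intermediate
4 | 2,4-dihydroxybenzaldehyde | Oc1ccc(C=O)c(O)c1 | starting material
5 | 2,4-bis(methoxymethoxy)benzaldehyde | COCOc1ccc(C=O)c(OCOC)c1 | intermediate
6 | [2,4-bis(methoxymethoxy)phenyl]methanol | COCOc1ccc(CO)c(OCOC)c1 | intermediate
7 | 2,4-bis(methoxymethoxy)benzyl methanesulfonate | COCOc1ccc(COS(C)(=O)=O)c(OCOC)c1 | intermediate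
8 | (2R,5R)-1-[2,4-bis(methoxymethoxy)benzyl]-2,5-dimethylthiolanium methanesulfonate | C[C@@H]1CC[C@@H](C)[S+]1Cc1ccc(OCOC)cc1OCOC.CS(=O)(=O)[O-] | intermediate
9 | (2R,5R)-1-[2,4-bis(methoxymethoxy)benzyl]-2,5-dimethylthiolanium tetrafluoroborate | C[C@@H]1CC[C@@H](C)[S+]1Cc1ccc(OCOC)cc1OCOC.F[B-](F)(F)F | intermediate
10 | 4-bromo-2,6-dimethoxybenzaldehyde | COc1cc(Br)cc(OC)c1C=O | starting material
11 | 4-bromo-2,6-dihydroxybenzaldehyde | Oc1cc(Br)cc(O)c1C=O | intermediate
12 | 4-bromo-2-hydroxy-6-(methoxymethoxy)benzaldehyde | COCOc1cc(Br)cc(O)c1C=O | intermediate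
13 | 5-bromo-2-formyl-3-(methoxymethoxy)phenyl tert-butyl carbonate | COCOc1cc(Br)cc(OC(=O)OC(C)(C)C)c1C=O | intermediate
14 | 5-bromobenzene-1,3-diol | Oc1cc(O)cc(Br)c1 | starting material
15 | 1-bromo-3,5-bis(methoxymethoxy)benzene | COCOc1cc(Br)cc(OCOC)c1 | intermediate
16 | [3,5-bis(methoxymethoxy)phenyl]lithium | [Li]c1cc(OCOC)cc(OCOC)c1 | intermediate
17 | lithium 5-bromo-2-{[3,5-bis(methoxymethoxy)phenyl](tert-butoxycarbonyloxy)methyl}-3-(methoxymethoxy)phenoxide (carbinol centre not defined) | [Li+].[O-]c1cc(Br)cc(OCOC)c1C(OC(=O)OC(C)(C)C)c1cc(OCOC)cc(OCOC)c1 | intermediate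
18 | (2R,5R)-2,5-dimethylthiolanium 2,4-bis(methoxymethoxy)benzylide | C[C@@H]1CC[C@@H](C)[S+]1[CH-]c1ccc(OCOC)cc1OCOC | intermediate
19 | 3-bromo-6-[3,5-bis(methoxymethoxy)benzylidene]-5-(methoxymethoxy)cyclohexa-2,4-dien-1-one (exocyclic geometry not defined) | O=C1C=C(Br)C=C(OCOC)C1=Cc1cc(OCOC)cc(OCOC)c1 | intermediate
20 | betaine: 5-bromo-3-(methoxymethoxy)-2-{(1R,2S)-1-[3,5-bis(methoxymethoxy)phenyl]-2-[2,4-bis(methoxymethoxy)phenyl]-2-[(2R,5R)-2,5-dimethylthiolanium-1-yl]ethyl}phenoxide | [O-]c1cc(Br)cc(OCOC)c1[C@@H](c1cc(OCOC)cc(OCOC)c1)[C@@H](c1ccc(OCOC)cc1OCOC)[S+]1[C@H](C)CC[C@H]1C | intermediate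
21 | (2R,3R)-6-bromo-2-[2,4-bis(methoxymethoxy)phenyl]-3-[3,5-bis(methoxymethoxy)phenyl]-4-(methoxymethoxy)-2,3-dihydro-1-benzofuran | Brc1cc(OCOC)c2c(c1)O[C@@H](c1ccc(OCOC)cc1OCOC)[C@@H]2c1cc(OCOC)cc(OCOC)c1 | intermediate
22 | 4-ethenylphenyl acetate | CC(=O)Oc1ccc(C=C)cc1 | starting material
23 | sodium 4-ethenylphenoxide | [Na+].[O-]c1ccc(C=C)cc1 | intermediate
24 | 1-ethenyl-4-(methoxymethoxy)benzene | COCOc1ccc(C=C)cc1 | intermediate
25 | 2-hydroxy-6-(methoxymethoxy)-4-{(E)-2-[4-(methoxymethoxy)phenyl]ethenyl}benzaldehyde | COCOc1ccc(/C=C/c2cc(O)c(C=O)c(OCOC)c2)cc1 | intermediate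
26 | tert-butyl 2-formyl-3-(methoxymethoxy)-5-{(E)-2-[4-(methoxymethoxy)phenyl]ethenyl}phenyl carbonate | COCOc1ccc(/C=C/c2cc(OC(=O)OC(C)(C)C)c(C=O)c(OCOC)c2)cc1 | intermediate
27 | 4-(hydroxymethyl)phenol | OCc1ccc(O)cc1 | starting material
28 | [4-(methoxymethoxy)phenyl]methanol | COCOc1ccc(CO)cc1 | intermediate
29 | 4-(methoxymethoxy)benzyl methanesulfonate | COCOc1ccc(COS(C)(=O)=O)cc1 | intermediate
30 | (2R,5R)-1-[4-(methoxymethoxy)benzyl]-2,5-dimethylthiolanium methanesulfonate | C[C@@H]1CC[C@@H](C)[S+]1Cc1ccc(OCOC)cc1.CS(=O)(=O)[O-] | intermediate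
31 | (2R,5R)-1-[4-(methoxymethoxy)benzyl]-2,5-dimethylthiolanium tetrafluoroborate | C[C@@H]1CC[C@@H](C)[S+]1Cc1ccc(OCOC)cc1.F[B-](F)(F)F | intermediate
32 | 6-lithio derivative of 21 (Li in place of Br, 2R,3R) | [Li]c1cc(OCOC)c2c(c1)O[C@@H](c1ccc(OCOC)cc1OCOC)[C@@H]2c1cc(OCOC)cc(OCOC)c1 | intermediate
33 | lithium phenoxide with benzylic tert-butyl carbonate from 32 and 26 (carbinol centre not defined) | [Li+].[O-]c1cc(/C=C/c2ccc(OCOC)cc2)cc(OCOC)c1C(OC(=O)OC(C)(C)C)c1cc(OCOC)c2c(c1)O[C@@H](c1ccc(OCOC)cc1OCOC)[C@@H]2c1cc(OCOC)cc(OCOC)c1 | intermediate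
34 | (2R,5R)-2,5-dimethylthiolanium 4-(methoxymethoxy)benzylide | C[C@@H]1CC[C@@H](C)[S+]1[CH-]c1ccc(OCOC)cc1 | intermediate
35 | ortho-quinone methide: 6-(arylmethylidene)-5-(methoxymethoxy)-3-{(E)-2-[4-(methoxymethoxy)phenyl]ethenyl}cyclohexa-2,4-dien-1-one, aryl = benzofuran-6-yl of unit B (exocyclic geometry not defined) | O=C1C=C(/C=C/c2ccc(OCOC)cc2)C=C(OCOC)C1=Cc1cc(OCOC)c2c(c1)O[C@@H](c1ccc(OCOC)cc1OCOC)[C@@H]2c1cc(OCOC)cc(OCOC)c1 | intermediate
36 | betaine: phenoxide of unit A with an R-configured diarylmethine carbon and an S-configured thiolanium-bearing benzylic carbon | [O-]c1cc(/C=C/c2ccc(OCOC)cc2)cc(OCOC)c1[C@@H](c1cc(OCOC)c2c(c1)O[C@@H](c1ccc(OCOC)cc1OCOC)[C@@H]2c1cc(OCOC)cc(OCOC)c1)[C@@H](c1ccc(OCOC)cc1)[S+]1[C@H](C)CC[C@H]1C | intermediate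
37 | octakis(methoxymethyl) ether of the target, (2R,3R,2'R,3'R), E | COCOc1ccc(/C=C/c2cc(OCOC)c3c(c2)O[C@@H](c2ccc(OCOC)cc2)[C@@H]3c2cc(OCOC)c3c(c2)O[C@@H](c2ccc(OCOC)cc2OCOC)[C@@H]3c2cc(OCOC)cc(OCOC)c2)cc1 | intermediate
38 | target, (2R,3R,2'R,3'R), E | Oc1ccc(/C=C/c2cc(O)c3c(c2)O[C@@H](c2ccc(O)cc2)[C@@H]3c2cc(O)c3c(c2)O[C@@H](c2ccc(O)cc2O)[C@@H]3c2cc(O)cc(O)c2)cc1 | target

**Step count**

Total step count: 17.
Longest linear sequence: 6 steps (10 → 11 → 12 → 13 → 21 → 37 → 38, that is steps 6, 7, 8, 10, 16, 17). The lines from 1 and from 4 are equally long.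

**Steps most likely to fail**

1. Step 16.
What may go wrong: decay of the benzylide (protonation, sigmatropic rearrangement, acylation by the carbonate) before the methide is released, self-condensation of the methide, or poor facial selectivity in the C2–C3 bond formation. Any cis ring formed must be removed before step 17, because acid would turn it into the wrong trans diastereomer.
Fallback (known chemistry; sets out from 25, 28 and 21, comes back at 38): Mitsunobu etherification of phenol 25 with alcohol 28 should give the benzyl ether aldehyde F1. Aryllithium 32 (from 21 and t-BuLi) adds to it to give the diarylcarbinol F2, which Dess–Martin periodinane oxidises to the diaryl ketone F3. Hydrazine hydrate converts this into the hydrazone F4, and MnO2 oxidises it to the diaryldiazomethane F5. With the enantiomer of Rh2(PTAD)4 that delivers 3R, F5 undergoes enantioselective intramolecular insertion of the donor/donor carbene into the OCH2Ar C–H bond. This gives the cis-dihydrobenzofuran F6 (2S,3R). The HCl/MeOH treatment of step 17 then removes the MOM groups and equilibrates C2 to trans through the para-quinone-methide-type cation, which leads to 38.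

2. Step 10.
What may go wrong: the same loss of ylide and methide as above, lithium–bromine exchange between 16 and 13 in competition with carbonyl addition, and erosion of face selectivity by the ortho MOM-oxy group of the benzylide.
Fallback (known chemistry; sets out from 12, 6 and 15, comes back at 21): Mitsunobu etherification of 12 with alcohol 6 gives the benzyl ether aldehyde F7. Aryllithium 16 adds to give the diarylcarbinol F8, and oxidation gives the diaryl ketone F9. Hydrazine gives the hydrazone F10, and MnO2 gives the diaryldiazomethane F11. Rh2(PTAD)4-catalysed C–H insertion gives the cis-dihydrobenzofuran F12 (2S,3R). Catalytic camphorsulfonic acid in dry CH2Cl2 epimerises C2 through the 2,4-dialkoxybenzyl cation to trans 21.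

3. Step 17.
What may go wrong: electrophilic attack of formaldehyde equivalents on the freed resorcinol rings, protonation of the stilbene, and solvolytic opening at C2', whose 2,4-dioxygenated aryl group ionises easily.
Fallback (sets out from 37, comes back at 38): acetal-to-silyl exchange with TESOTf and 2,2'-bipyridyl in CH2Cl2 at 0 °C under non-acidic conditions gives the octakis(triethylsilyl) ether F13. Buffered fluoride (HF·pyridine or TBAF/AcOH, THF, 0 °C) then cleaves it to 38.

**Further compounds**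

F1 | step 16 | 2-{[4-(methoxymethoxy)phenyl]methoxy}-6-(methoxymethoxy)-4-{(E)-2-[4-(methoxymethoxy)phenyl]ethenyl}benzaldehyde | COCOc1ccc(/C=C/c2cc(OCc3ccc(OCOC)cc3)c(C=O)c(OCOC)c2)cc1
F2 | step 16 | diarylcarbinol from F1 and 32 (carbinol centre not defined) | COCOc1ccc(/C=C/c2cc(OCc3ccc(OCOC)cc3)c(C(O)c3cc(OCOC)c4c(c3)O[C@@H](c3ccc(OCOC)cc3OCOC)[C@@H]4c3cc(OCOC)cc(OCOC)c3)c(OCOC)c2)cc1
F3 | step 16 | diaryl ketone from F2 | COCOc1ccc(/C=C/c2cc(OCc3ccc(OCOC)cc3)c(C(=O)c3cc(OCOC)c4c(c3)O[C@@H](c3ccc(OCOC)cc3OCOC)[C@@H]4c3cc(OCOC)cc(OCOC)c3)c(OCOC)c2)cc1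
F4 | step 16 | hydrazone of F3 (C=N geometry not defined) | COCOc1ccc(/C=C/c2cc(OCc3ccc(OCOC)cc3)c(C(=NN)c3cc(OCOC)c4c(c3)O[C@@H](c3ccc(OCOC)cc3OCOC)[C@@H]4c3cc(OCOC)cc(OCOC)c3)c(OCOC)c2)cc1
F5 | step 16 | diaryldiazomethane from F4 | COCOc1ccc(/C=C/c2cc(OCc3ccc(OCOC)cc3)c(C(=[N+]=[N-])c3cc(OCOC)c4c(c3)O[C@@H](c3ccc(OCOC)cc3OCOC)[C@@H]4c3cc(OCOC)cc(OCOC)c3)c(OCOC)c2)cc1
F6 | step 16 | C2 epimer of 37, cis in unit A (2S,3R,2'R,3'R) | COCOc1ccc(/C=C/c2cc(OCOC)c3c(c2)O[C@H](c2ccc(OCOC)cc2)[C@@H]3c2cc(OCOC)c3c(c2)O[C@@H](c2ccc(OCOC)cc2OCOC)[C@@H]3c2cc(OCOC)cc(OCOC)c2)cc1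
F7 | step 10 | 4-bromo-2-{[2,4-bis(methoxymethoxy)phenyl]methoxy}-6-(methoxymethoxy)benzaldehyde | COCOc1ccc(COc2cc(Br)cc(OCOC)c2C=O)c(OCOC)c1
F8 | step 10 | diarylcarbinol from F7 and 16 (racemic centre) | COCOc1ccc(COc2cc(Br)cc(OCOC)c2C(O)c2cc(OCOC)cc(OCOC)c2)c(OCOC)c1
F9 | step 10 | diaryl ketone from F8 | COCOc1ccc(COc2cc(Br)cc(OCOC)c2C(=O)c2cc(OCOC)cc(OCOC)c2)c(OCOC)c1
F10 | step 10 | hydrazone of F9 (C=N geometry not defined) | COCOc1ccc(COc2cc(Br)cc(OCOC)c2C(=NN)c2cc(OCOC)cc(OCOC)c2)c(OCOC)c1
F11 | step 10 | diaryldiazomethane from F10 | COCOc1ccc(COc2cc(Br)cc(OCOC)c2C(=[N+]=[N-])c2cc(OCOC)cc(OCOC)c2)c(OCOC)c1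
F12 | step 10 | C2 epimer of 21, cis (2S,3R) | Brc1cc(OCOC)c2c(c1)O[C@H](c1ccc(OCOC)cc1OCOC)[C@@H]2c1cc(OCOC)cc(OCOC)c1
F13 | step 17 | octakis(triethylsilyl) ether of the target (2R,3R,2'R,3'R) | CC[Si](CC)(CC)Oc1ccc(/C=C/c2cc(O[Si](CC)(CC)CC)c3c(c2)O[C@@H](c2ccc(O[Si](CC)(CC)CC)cc2)[C@@H]3c2cc(O[Si](CC)(CC)CC)c3c(c2)O[C@@H](c2ccc(O[Si](CC)(CC)CC)cc2O[Si](CC)(CC)CC)[C@@H]3c2cc(O[Si](CC)(CC)CC)cc(O[Si](CC)(CC)CC)c2)cc1
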